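Assumption: (2S)-naringenin (1) is taken to be purchasable in high enantiomeric purity. Much commercial naringenin is racemic, so the batch should be checked by chiral HPLC before use.

## Structural features

The target is a flavanone (2-arylchroman-4-one): the phloroglucinol-type ring A is fused to the dihydropyranone ring C through C4a and C8a, and the 4-hydroxyphenyl ring B is attached at C2. Free hydroxyls sit at C5, C7 and C4', and three 3-methylbut-2-enyl (prenyl) chains are bound through their CH2 carbons to C6 and C8 of ring A and to C3' of ring B. C2 is the only stereocentre (S), has no stereogenic neighbour and is a benzylic ether carbon beta to the C4 ketone, so a base that enolises C3 can expel O1, open ring C to the 2'-hydroxychalcone and erase the configuration on reclosure. The three trisubstituted olefins are also fragile: each lies ortho to a phenol, so strong acid closes them to 2,2-dimethylchromans or hydrates them, and oxidants attack them and the electron-rich ring A. The skeleton is not the problem, because rings A, B and C and the C2 configuration are those of (2S)-naringenin; the real difficulty is to attach three prenyl groups to carbon at exactly C6, C8 and C3', without O-alkylation, without geminal dialkylation of ring A and without racemisation. The key step exploits the fact that C6 and C8 (ortho and para to the ring A oxygens) and C3' (ortho to the 4'-hydroxyl, para position blocked by C1') are the carbons an electrophilic halogen attacks. Three aryl iodides placed there can be turned into the three aryl–CH2 bonds by palladium-catalysed coupling with a prenyltin reagent.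

## Logic of the disconnections

**9 back to 8.** The bonds cut are the two phenolic O–CH2 bonds of the acetal ethers at O7 and O4'; no skeletal bond is touched. The cut is made because the 7- and 4'-hydroxyls are acidic enough to protonolyse an allylstannane and must be masked during the coupling. Acetal ethers are inert to zerovalent palladium and to tin and go on under a weak amine base. The 5-hydroxyl needs no mask: it is locked in a hydrogen bond to the C4 carbonyl, and masking it would need a strong base that opens ring C. The gain is a coupling substrate with one weakly acidic proton only. The demand on the forward step is an acid mild enough to spare three prenyl olefins ortho to phenols and the C2 centre.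

**8 back to 6 and 7.** The bonds cut are C6–CH2, C8–CH2 and C3'–CH2, all three in one operation. They are cut here because each of these ring carbons can carry an iodide placed by electrophilic substitution. The regiochemistry of prenylation is thereby decided before any carbon is added, and O-prenylation and geminal diprenylation are excluded by mechanism. The gain is large: fifteen carbons leave, and what remains has the carbon skeleton and stereocentre of 1. The forward step must couple three times, twice at di-ortho-substituted carbons, with linear selectivity at each site and without base.

**6 back to 4 and 5.** The bonds cut are again the two O–CH2 acetal bonds, now on the triiodide. Protection is placed after halogenation on purpose. The free 4'-hydroxyl is what makes C3' reactive enough to be iodinated, and the free ring A phenols make C6 and C8 react without acid. The demand is selective etherification of the two acidic phenols, one of them flanked by two iodines, with a base too weak to enolise C3.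

**4 back to 1 and 2, through 3.** The bonds cut are the three C–I bonds. Ring A is far more nucleophilic than ring B, so the first two equivalents of 2 are consumed at C6 and C8 (stage 3) and the third is directed to ring B by acid activation. The gain is arrival at a chiral-pool material that already holds every ring and the stereocentre. The demand is to stop ring B at mono-iodination and to avoid conditions that racemise C2.

## Other disconnections considered

Alternative 1: The cut removes O1–C2 and C3–C4 together and divides the molecule into a ring A salicylaldehyde, 2-hydroxy-4,6-bis(tert-butyldimethylsilyloxy)-3,5-diprenylbenzaldehyde A1, and a ring B styrene, 4-(tert-butyldimethylsilyloxy)-3-prenylstyrene A2.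
- Forward key step: A1 would be condensed with trimethyl orthoformate A3 under a confined chiral Brønsted acid to form a 4-methoxy ortho-quinone methide. This adds A2 in an inverse-demand [4+2] cycloaddition to give the 2,4-cis 4-methoxyflavan A4. C4 would then be raised to the ketone, giving flavanone A5, and the silyl ethers would be removed to reach 9.
- In favour: the plan is convergent, uses no tin, and builds ring C and C2 in one step. C2 is set by the catalyst, so either enantiomer is accessible and nothing depends on the optical purity of 1. On this point it is the better plan.
- Against: A1 and A2 must each be made in several steps, and C-diprenylation of a phloroglucinol aldehyde is the very regiochemical problem the target poses. The quinone methide is pentasubstituted and flanked at C5 by a silyloxy group, so its fit in a confined catalyst pocket is uncertain. A styrene and prenyl olefins are exposed to a strong acid. The C4 methyl ether of A4 must afterwards be oxidised in the presence of three prenylarenes, which are themselves prone to oxidation. The C4 stereocentre is made only to be destroyed.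
- Comparison: on structure it builds what the chosen plan buys intact. On mechanism it offers catalyst control of C2 but puts the fragile olefins through acid and oxidant. On step economy it needs roughly ten or more operations against four.

Alternative 2: The cut is C4a–C5, so that ring A is unravelled into a polyketide-like chain on a preformed ring C. The precursor is methyl 2,4-diprenyl-3-oxo-4-[(2S)-2-(4-methoxymethoxy-3-prenylphenyl)-4-oxo-2,3-dihydropyran-6-yl]butanoate A6.
- Forward key step: a magnesium alkoxide would generate the vinylogous enolate of A6. It acylates through C4a on the terminal ester in a Claisen (Dieckmann-type) closure and the product tautomerises to the phloroglucinol A7, which is one acetal cleavage from 9.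
- In favour: the prenyl groups of ring A are set by enolate C-alkylation of a beta-dicarbonyl chain, which is as unambiguous as the iodination logic (equal). A7 needs one deprotection, so the end game is equal and the protecting-group count is lower (better).
- Against: A6 is a sensitive polycarbonyl compound. Its synthesis includes a separate asymmetric construction of C2 and is long. The basic closure can acylate on oxygen to pyrones or close through the wrong carbon. The same base can eliminate O1 from the dihydropyranone or from the product flavanone, so C2 is at risk in the key step itself.
- Comparison: on structure it is elegant but builds ring A from scratch. On mechanism the base-mediated closure is less safe for C2 than a base-free coupling. On step economy it is far longer.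

Alternative 3: The cut is O1–C8a. The precursor is the syn-diol aryl triflate (1S,3R)-1-[4-(methoxymethoxy)-3-prenylphenyl]-3-[2,4-bis(methoxymethoxy)-3,5-diprenyl-6-(trifluoromethanesulfonyloxy)phenyl]propane-1,3-diol A8.
- Forward key step: a palladium catalyst carrying a bulky di-tert-butyl biarylphosphine, with a carbonate base, would join the C2 hydroxyl to C8a with retention. This gives the 2,4-trans flavan-4-ol A9. Oxidation at C4 would give the tris-acetal flavanone A10, and cleavage of three acetal ethers would give 9.
- In favour: C2 is set by standard asymmetric carbonyl chemistry. No bond to C2 is made or broken in the closure, and no ketone is present while base is used, so the stereocentre is as safe as in the chosen plan or safer (equal or better). All three phenols are protected alike.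
- Against: A8 has a hexasubstituted ring A whose triflate is flanked by a prenyl group and the side chain. Oxidative addition and C–O reductive elimination at such a hindered, electron-rich carbon are demanding. Beta-hydride elimination from the palladium alkoxide and insertion of the neighbouring olefin compete. Two further steps follow the closure, and the C4 carbinol stereocentre is sacrificial.
- Comparison: on structure it assembles the skeleton linearly. On mechanism it is stereochemically secure but sterically the hardest closure of the three. On step economy it is well over twice as long as the chosen plan.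

Key step: step 3

## Route

Step 1
Reactants: 1 (2S)-naringenin; 2 N-iodosuccinimide
Product: 4 (2S)-6,8,3'-triiodonaringenin, via (2S)-6,8-diiodonaringenin 3 (not isolated)
Conditions: 2 (2.05 equiv), MeCN–THF, 0 °C, dark; then 2 (1.05 equiv), TsOH·H2O (10 mol%), 0 °C → rt; aq Na2S2O3 work-up
Reagents that add atoms: N-iodosuccinimide (2), O=C1CCC(=O)N1I
Why: Electrophilic aromatic iodination: the doubly activated C6 and C8 of ring A react first without acid, then acid-activated 2 iodinates ring B ortho to the 4'-hydroxyl, where the first iodine deactivates the ring so that one equivalent should stop at C3'; C2 is not involved and no base is present.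

Step 2
Reactants: 4 (2S)-6,8,3'-triiodonaringenin; 5 chloromethyl methyl ether
Product: 6 (2S)-5-hydroxy-6,8,3'-triiodo-7,4'-bis(methoxymethoxy)flavanone
Conditions: 5 (2.3 equiv), i-Pr2NEt (3 equiv), CH2Cl2, 0 °C → rt
Reagents that add atoms: chloromethyl methyl ether (5), COCCl
Why: O-Alkylation of the two acidic phenols (methoxymethyl ether formation); the 5-hydroxyl is hydrogen-bonded to the C4 carbonyl and should stay free with limited 5, and a hindered amine at or below room temperature should be too weak to enolise C3 and open ring C, so C2 stays S.

Step 3
Reactants: 6 (2S)-5-hydroxy-6,8,3'-triiodo-7,4'-bis(methoxymethoxy)flavanone; 7 tributyl(3-methylbut-2-enyl)stannane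
Product: 8 (2S)-5-hydroxy-7,4'-bis(methoxymethoxy)-6,8,3'-triprenylflavanone
Conditions: 7 (4.5 equiv), Pd(PPh3)4 (15 mol%), degassed DMF, 90 °C, Ar, dark; aq KF work-up
Reagents that add atoms: tributyl(3-methylbut-2-enyl)stannane (7), CCCC[Sn](CCCC)(CCCC)CC=C(C)C
Why: This is a threefold Stille (Migita–Kosugi–Stille) coupling: zerovalent palladium adds oxidatively to each C–I bond of 6, the prenyl group passes from tin to palladium, and reductive elimination forms the aryl–CH2 bond at C6, C8 and C3' in turn. The closest known reaction type is the Stille prenylation of a single ortho-oxygenated aryl iodide with 7 under Pd(PPh3)4 in DMF, here carried out three times on one substrate. No ring is closed and no stereocentre is created; C2 is a spectator and should be kept because the medium contains no base that could open ring C by retro-oxa-Michael elimination. The selectivity needed is linear (alpha) over branched (gamma) coupling at every site: the prenylpalladium intermediate can equilibrate between its two allyl termini, and with PPh3 on the metal reductive elimination should take place at the unsubstituted CH2 end, the more so at C6 and C8, where two ortho oxygen substituents leave no room for a quaternary 1,1-dimethylallyl carbon. Coupling must also outrun hydrodeiodination, which the iodide leaving groups, the polar solvent and the excess of 7 should secure. The acetal ethers at O7 and O4' remove the two acidic phenols that would protonolyse 7, and the remaining 5-hydroxyl is held in a hydrogen bond to the C4 carbonyl and is too weak an acid to do so.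

Step 4
Reactants: 8 (2S)-5-hydroxy-7,4'-bis(methoxymethoxy)-6,8,3'-triprenylflavanone
Product: 9 (2S)-5,7,4'-trihydroxy-6,8,3'-triprenylflavanone
Conditions: HCl (1 M in MeOH), 40 °C
Reagents that add atoms: none
Why: Acid-catalysed acetal methanolysis (methoxymethyl ether cleavage), in which the protonated acetal releases the phenol and methanol captures the methoxymethyl cation; dilute acid at 40 °C for a monitored time should spare the prenyl olefins, and C2 should stay S because no base is present and acid-induced ring opening of a 5-hydroxyflavanone is slow.

## Compound list

1 | (2S)-naringenin, (2S)-5,7-dihydroxy-2-(4-hydroxyphenyl)chroman-4-one | Oc1ccc([C@@H]2CC(=O)c3c(O)cc(O)cc3O2)cc1 | starting material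
2 | N-iodosuccinimide | O=C1CCC(=O)N1I | starting material
3 | (2S)-6,8-diiodonaringenin, (2S)-5,7-dihydroxy-2-(4-hydroxyphenyl)-6,8-diiodochroman-4-one | Oc1ccc([C@@H]2CC(=O)c3c(O)c(I)c(O)c(I)c3O2)cc1 | intermediate
4 | (2S)-6,8,3'-triiodonaringenin, (2S)-5,7-dihydroxy-2-(4-hydroxy-3-iodophenyl)-6,8-diiodochroman-4-one | Oc1ccc([C@@H]2CC(=O)c3c(O)c(I)c(O)c(I)c3O2)cc1I | intermediate
5 | chloromethyl methyl ether | COCCl | starting material
6 | (2S)-5-hydroxy-6,8,3'-triiodo-7,4'-bis(methoxymethoxy)flavanone, (2S)-5-hydroxy-6,8-diiodo-2-[3-iodo-4-(methoxymethoxy)phenyl]-7-(methoxymethoxy)chroman-4-one | COCOc1ccc([C@@H]2CC(=O)c3c(O)c(I)c(OCOC)c(I)c3O2)cc1I | intermediate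
7 | tributyl(3-methylbut-2-enyl)stannane | CCCC[Sn](CCCC)(CCCC)CC=C(C)C | starting material
8 | (2S)-5-hydroxy-7,4'-bis(methoxymethoxy)-6,8,3'-triprenylflavanone, (2S)-5-hydroxy-7-(methoxymethoxy)-2-[4-(methoxymethoxy)-3-(3-methylbut-2-enyl)phenyl]-6,8-bis(3-methylbut-2-enyl)chroman-4-one | CC(C)=CCc1cc([C@@H]2CC(=O)c3c(O)c(CC=C(C)C)c(OCOC)c(CC=C(C)C)c3O2)ccc1OCOC | intermediate
9 | (2S)-5,7,4'-trihydroxy-6,8,3'-triprenylflavanone, (2S)-5,7-dihydroxy-2-[4-hydroxy-3-(3-methylbut-2-enyl)phenyl]-6,8-bis(3-methylbut-2-enyl)chroman-4-one | CC(C)=CCc1cc([C@@H]2CC(=O)c3c(O)c(CC=C(C)C)c(O)c(CC=C(C)C)c3O2)ccc1O | target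

Total step count: 4. Longest linear sequence: 4 steps (1 → 4 → 6 → 8 → 9).

## Least certain steps

**Step 3 (key step).** The most likely failures are gamma-coupling at one or more of the three sites, which multiplies into isomer mixtures, and incomplete coupling at the di-ortho-substituted C6 and C8 with hydrodeiodination taking over as the catalyst ages. Both arise from the unsymmetrical allyl group and from slow transmetalation at hindered arylpalladium centres.

Fallback, from 6 back to 8: 6 would be coupled under the same Pd(PPh3)4 conditions with allyltributylstannane. Its allyl group is symmetrical and transfers faster, so no alpha/gamma question arises. The product would be (2S)-6,8,3'-triallyl-5-hydroxy-7,4'-bis(methoxymethoxy)flavanone F1. Threefold olefin cross-metathesis of F1 with a large excess of 2-methyl-2-butene, using the second-generation Grubbs catalyst RuCl2(=CHPh)(PCy3)(H2IMes) in CH2Cl2 at 40 °C in a closed vessel, should turn each allyl into a prenyl group and rejoin the route at 8.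

**Step 1.** The risk is over-iodination of ring B at C5', or its counterpart, incomplete iodination at C3'. The second ortho position is only moderately deactivated by the first iodine, and the resulting phenol mixtures would be hard to separate.

Fallback, from 3 back to 6: the first stage would be stopped and 3 isolated. 3 would be etherified with 5 and i-Pr2NEt as in step 2 to give (2S)-5-hydroxy-6,8-diiodo-7,4'-bis(methoxymethoxy)flavanone F2. Ring B would then be iodinated as its aryl ether with 2 (1.1 equiv) and catalytic CF3CO2H in MeCN at 0 °C to room temperature. Ring A is fully substituted, no phenoxide pathway exists, and an ortho-iodo aryl ether is strongly deactivated, so substitution should stop at C3' and give 6.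

**Step 4.** The risk is acid-induced cyclisation of a prenyl group onto its neighbouring free phenol, or addition of methanol or water to the olefins. This becomes more likely if the hindered 7-acetal between two prenyl groups cleaves slowly and the reaction has to be forced.

Fallback, from 4 to 9: the acetal protection would be replaced by silyl ethers that are cleaved without protic acid. 4 with tert-butyldimethylsilyl chloride and imidazole in DMF should give (2S)-7,4'-bis(tert-butyldimethylsilyloxy)-5-hydroxy-6,8,3'-triiodoflavanone F3. Coupling with 7 under the rigorously dry conditions of step 3 should give (2S)-7,4'-bis(tert-butyldimethylsilyloxy)-5-hydroxy-6,8,3'-triprenylflavanone F4. Et3N·3HF in THF at 0 °C should then release 9 directly.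

**Step 2.** The risks are sluggish etherification of the 7-hydroxyl between two iodines, partial alkylation of the 5-hydroxyl when more reagent is added to compensate, and slow base-induced opening of ring C with erosion of the C2 configuration during a prolonged reaction.

Fallback, from 1 back to 6: the order would be reversed. 1 would be etherified first with 5 and i-Pr2NEt, while both phenols are unhindered, to give (2S)-5-hydroxy-7,4'-bis(methoxymethoxy)flavanone F5. F5 would then be iodinated at C6, C8 and C3' with 2 (3.3 equiv) and catalytic CF3CO2H in MeCN to give 6.

## Further compounds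

F1 | step 3 | (2S)-6,8,3'-triallyl-5-hydroxy-7,4'-bis(methoxymethoxy)flavanone | C=CCc1cc([C@@H]2CC(=O)c3c(O)c(CC=C)c(OCOC)c(CC=C)c3O2)ccc1OCOC
F2 | step 1 | (2S)-5-hydroxy-6,8-diiodo-7,4'-bis(methoxymethoxy)flavanone | COCOc1ccc([C@@H]2CC(=O)c3c(O)c(I)c(OCOC)c(I)c3O2)cc1
F3 | step 4 | (2S)-7,4'-bis(tert-butyldimethylsilyloxy)-5-hydroxy-6,8,3'-triiodoflavanone | CC(C)(C)[Si](C)(C)Oc1ccc([C@@H]2CC(=O)c3c(O)c(I)c(O[Si](C)(C)C(C)(C)C)c(I)c3O2)cc1I
F4 | step 4 | (2S)-7,4'-bis(tert-butyldimethylsilyloxy)-5-hydroxy-6,8,3'-triprenylflavanone | CC(C)=CCc1cc([C@@H]2CC(=O)c3c(O)c(CC=C(C)C)c(O[Si](C)(C)C(C)(C)C)c(CC=C(C)C)c3O2)ccc1O[Si](C)(C)C(C)(C)C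
F5 | step 2 | (2S)-5-hydroxy-7,4'-bis(methoxymethoxy)flavanone | COCOc1ccc([C@@H]2CC(=O)c3c(O)cc(OCOC)cc3O2)cc1
A1 | alternative 1 | 2-hydroxy-4,6-bis(tert-butyldimethylsilyloxy)-3,5-bis(3-methylbut-2-enyl)benzaldehyde | O=Cc1c(O)c(CC=C(C)C)c(O[Si](C)(C)C(C)(C)C)c(CC=C(C)C)c1O[Si](C)(C)C(C)(C)C
A2 | alternative 1 | tert-butyldimethyl[2-(3-methylbut-2-enyl)-4-vinylphenoxy]silane | C=Cc1ccc(O[Si](C)(C)C(C)(C)C)c(CC=C(C)C)c1
A3 | alternative 1 | trimethyl orthoformate | COC(OC)OC
A4 | alternative 1 | (2S,4S)-4-methoxy-5,7,4'-tris(tert-butyldimethylsilyloxy)-6,8,3'-triprenylflavan (2,4-cis) | CC(C)=CCc1cc([C@@H]2C[C@H](OC)c3c(O[Si](C)(C)C(C)(C)C)c(CC=C(C)C)c(O[Si](C)(C)C(C)(C)C)c(CC=C(C)C)c3O2)ccc1O[Si](C)(C)C(C)(C)C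
A5 | alternative 1 | (2S)-5,7,4'-tris(tert-butyldimethylsilyloxy)-6,8,3'-triprenylflavanone | CC(C)=CCc1cc([C@@H]2CC(=O)c3c(O[Si](C)(C)C(C)(C)C)c(CC=C(C)C)c(O[Si](C)(C)C(C)(C)C)c(CC=C(C)C)c3O2)ccc1O[Si](C)(C)C(C)(C)C
A6 | alternative 2 | methyl 2,4-bis(3-methylbut-2-enyl)-3-oxo-4-[(2S)-2-[4-(methoxymethoxy)-3-(3-methylbut-2-enyl)phenyl]-4-oxo-2,3-dihydropyran-6-yl]butanoate (chain centres unspecified) | COC(=O)C(CC=C(C)C)C(=O)C(CC=C(C)C)C1=CC(=O)C[C@@H](c2ccc(OCOC)c(CC=C(C)C)c2)O1
A7 | alternative 2 | (2S)-5,7-dihydroxy-4'-(methoxymethoxy)-6,8,3'-triprenylflavanone | CC(C)=CCc1cc([C@@H]2CC(=O)c3c(O)c(CC=C(C)C)c(O)c(CC=C(C)C)c3O2)ccc1OCOC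
A8 | alternative 3 | (1S,3R)-1-[4-(methoxymethoxy)-3-(3-methylbut-2-enyl)phenyl]-3-[2,4-bis(methoxymethoxy)-3,5-bis(3-methylbut-2-enyl)-6-(trifluoromethanesulfonyloxy)phenyl]propane-1,3-diol | CC(C)=CCc1cc([C@@H](O)C[C@@H](O)c2c(OCOC)c(CC=C(C)C)c(OCOC)c(CC=C(C)C)c2OS(=O)(=O)C(F)(F)F)ccc1OCOC
A9 | alternative 3 | (2S,4R)-5,7,4'-tris(methoxymethoxy)-6,8,3'-triprenylflavan-4-ol (2,4-trans) | CC(C)=CCc1cc([C@@H]2C[C@@H](O)c3c(OCOC)c(CC=C(C)C)c(OCOC)c(CC=C(C)C)c3O2)ccc1OCOC
A10 | alternative 3 | (2S)-5,7,4'-tris(methoxymethoxy)-6,8,3'-triprenylflavanone | CC(C)=CCc1cc([C@@H]2CC(=O)c3c(OCOC)c(CC=C(C)C)c(OCOC)c(CC=C(C)C)c3O2)ccc1OCOC
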